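**Retrosynthetic overview**
- The target is traced back to its pyranone (ring-oxygen) analogue; the N–OMe nitrogen is put in last by O→N exchange. The C8 methyl ether comes from a C8 ketone by reagent-controlled reduction and O-methylation.
- Key disconnection C8–C8a: the carbocycle is closed by an aldehyde-derived acyl anion equivalent (C8) attacking the unfunctionalised C–H carbon C8a of the pyranone, followed by dehydrogenation. Both carbons are electrophilic by nature.
- Disconnection C4a–C5: an enantioselective redox-relay Heck reaction of a pyranonylboronic acid with (Z)-dodec-3-en-1-ol sets C5 and delivers the C8 aldehyde in the same step.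
- Building blocks: maltol methyl ether (brominated, then borylated) and nonanal plus a 3-hydroxypropyl phosphonium salt (Wittig).
- Ring order: pyranone ring bought, carbocycle closed onto it (key step), pyridone ring formed last by heteroatom exchange.

The ligand in step 4 is used as the enantiomer that, paired with the (Z)-alkenol, delivers (S) at C5.

**Route**

Step 1
Reactants: 1 3-methoxy-2-methyl-4H-pyran-4-one
Product: 2 5-bromo-3-methoxy-2-methyl-4H-pyran-4-one
Conditions: Br2 (1.05 equiv), NaOAc (1.2 equiv), AcOH, 20 °C
Reagents that add atoms: bromine, BrBr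
Why: Electrophilic bromination of a vinylogous ester: C5 is the only free carbon that is both α to the carbonyl and β to the ring oxygen, so bromonium attack and buffered loss of H+ give the α-bromo enone regioselectively; no stereocentre is formed.

Step 2
Reactants: 2 5-bromo-3-methoxy-2-methyl-4H-pyran-4-one
Product: 3 (5-methoxy-6-methyl-4-oxo-4H-pyran-3-yl)boronic acid
Conditions: B2(OH)4 (1.5 equiv), Pd(OAc)2 (2 mol%), 2-dicyclohexylphosphino-2',4',6'-triisopropylbiphenyl (XPhos, 4 mol%), KOAc (3 equiv), EtOH, 80 °C; aqueous work-up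
Reagents that add atoms: tetrahydroxydiboron, OB(O)B(O)O
Why: Miyaura borylation: zerovalent palladium inserts into the vinylic C–Br bond, acetate-assisted transmetalation with the diboron and reductive elimination follow, and tetrahydroxydiboron gives the free boronic acid needed in step 4.

Step 3
Reactants: 4 nonanal; 5 (3-hydroxypropyl)triphenylphosphonium bromide
Product: 7 (Z)-dodec-3-en-1-ol, via oxido ylide 6 (not isolated)
Conditions: 5 (1.1 equiv), NaN(SiMe3)2 (2.1 equiv), THF, −78 → 0 °C; then 4, −78 → 20 °C; H2O; chromatography on AgNO3-impregnated silica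
Reagents that add atoms: none
Why: Wittig olefination with a non-stabilised ylide at low temperature gives the Z-alkene through the kinetic cis-oxaphosphetane; the minor E isomer is removed because alkene geometry decides the sense of induction in step 4.

Step 4
Reactants: 3 (5-methoxy-6-methyl-4-oxo-4H-pyran-3-yl)boronic acid (2.0 equiv); 7 (Z)-dodec-3-en-1-ol (1.0 equiv)
Product: 8 (S)-4-(5-methoxy-6-methyl-4-oxo-4H-pyran-3-yl)dodecanal
Conditions: Pd(MeCN)2(OTs)2 (6 mol%), Cu(OTf)2 (6 mol%), 4-tert-butyl-2-[5-(trifluoromethyl)pyridin-2-yl]-4,5-dihydrooxazole (13 mol%, one antipode, selected to give 8), 3 Å molecular sieves, O2 (1 atm), DMF, 20 °C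
Reagents that add atoms: none
Why: Sigman enantioselective redox-relay oxidative Heck reaction: the pyranonyl–palladium species adds across the alkene with the heteroaryl group going to the carbon remote from the hydroxyl, the ligand-controlled migratory insertion sets C5 as (S), and palladium then walks along the chain by β-hydride elimination and reinsertion until it leaves as the aldehyde.

Step 5
Reactants: 8 (S)-4-(5-methoxy-6-methyl-4-oxo-4H-pyran-3-yl)dodecanal
Product: 10 (S)-3-methoxy-2-methyl-5-octyl-6,7-dihydro-4H-chromene-4,8(5H)-dione, via dihydropyranone Stetter adduct 9 (not isolated)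
Conditions: 2-(pentafluorophenyl)-6,7-dihydro-5H-pyrrolo[2,1-c][1,2,4]triazol-2-ium tetrafluoroborate (20 mol%), KN(SiMe3)2 (18 mol%), toluene (0.02 M), 40 °C; then AcOH (0.5 equiv), 2,3-dichloro-5,6-dicyano-1,4-benzoquinone (DDQ, 1.1 equiv), 20 °C, one pot
Reagents that add atoms: none
Why: Proposed new method: the carbene turns the aldehyde into a Breslow intermediate (acyl anion equivalent) whose C8 attacks C8a, the β-carbon of the pyranone enone, in a 6-endo Stetter-type conjugate addition that joins two normally electrophilic carbons; proton transfer releases the catalyst and DDQ then dehydrogenates the doubly activated C4a–H/C8a–H pair to restore the pyranone, so the transient C4a/C8a centres vanish and C5 is untouched; the closest known chemistry is the triazolium-catalysed intramolecular Stetter reaction of aliphatic aldehydes onto enones (normally exo mode) and the DDQ dehydrogenation of chromanones to chromones.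

Step 6
Reactants: 10 (S)-3-methoxy-2-methyl-5-octyl-6,7-dihydro-4H-chromene-4,8(5H)-dione
Product: 11 (5S,8R)-8-hydroxy-3-methoxy-2-methyl-5-octyl-5,6,7,8-tetrahydro-4H-chromen-4-one
Conditions: (S)-1-methyl-3,3-diphenyltetrahydro-1H,3H-pyrrolo[1,2-c][1,3,2]oxazaborole (15 mol%), BH3·SMe2 (0.7 equiv), THF, −20 °C; then 1 M HCl
Reagents that add atoms: none
Why: Corey–Bakshi–Shibata reduction: the (S)-oxazaborolidine delivers hydride to the Si face of the aryl-type ketone (heteroaryl C8a large, C7H2 small, as with 1-tetralone), which gives the (8R)-alcohol with OH cis to the octyl group; the vinylogous-ester carbonyl at C4 is not reduced.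

Step 7
Reactants: 11 (5S,8R)-8-hydroxy-3-methoxy-2-methyl-5-octyl-5,6,7,8-tetrahydro-4H-chromen-4-one
Product: 13 (5S,8R)-3,8-dimethoxy-2-methyl-5-octyl-5,6,7,8-tetrahydro-4H-chromen-4-one, via sodium alkoxide 12 (not isolated)
Conditions: NaH (1.05 equiv), THF, 0 °C; then MeI (1.5 equiv), 0 → 20 °C
Reagents that add atoms: iodomethane, CI
Why: Williamson ether synthesis: the secondary alkoxide is methylated by SN2 at iodomethane, no bond to C8 is broken, so the (8R) configuration is kept; only 1.05 equiv of base is used to avoid deprotonating the 2-methyl group.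

Step 8
Reactants: 13 (5S,8R)-3,8-dimethoxy-2-methyl-5-octyl-5,6,7,8-tetrahydro-4H-chromen-4-one
Product: 14 (5S,8R)-1,3,8-trimethoxy-2-methyl-5-octyl-5,6,7,8-tetrahydroquinolin-4(1H)-one (Waltherione K)
Conditions: MeONH2·HCl (5 equiv), pyridine, 80 °C, sealed tube
Reagents that add atoms: O-methylhydroxylamine hydrochloride, CON.Cl
Why: Pyranone-to-pyridone exchange (amine addition at a ring carbon next to oxygen, ring opening, recyclisation with loss of water), the reaction type used to turn maltol ethers into N-substituted 3-alkoxy-2-methylpyridin-4-ones; the ring oxygen is replaced by N–OMe and no bond at C5 or C8 is broken.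

**Compound list**

1 | 3-methoxy-2-methyl-4H-pyran-4-one (maltol methyl ether) | Cc1occc(=O)c1OC | starting material
2 | 5-bromo-3-methoxy-2-methyl-4H-pyran-4-one | Cc1occ(Br)c(=O)c1OC | intermediate
3 | (5-methoxy-6-methyl-4-oxo-4H-pyran-3-yl)boronic acid | Cc1occ(B(O)O)c(=O)c1OC | intermediate
4 | nonanal | CCCCCCCCC=O | starting material
5 | (3-hydroxypropyl)triphenylphosphonium bromide | [Br-].OCCC[P+](c1ccccc1)(c1ccccc1)c1ccccc1 | starting material
6 | sodium 3-(triphenylphosphoranylidene)propan-1-olate (oxido ylide, not isolated) | [Na+].[O-]CCC=P(c1ccccc1)(c1ccccc1)c1ccccc1 | intermediate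
7 | (Z)-dodec-3-en-1-ol | CCCCCCCC/C=C\CCO | intermediate
8 | (S)-4-(5-methoxy-6-methyl-4-oxo-4H-pyran-3-yl)dodecanal | CCCCCCCC[C@@H](CCC=O)c1coc(C)c(OC)c1=O | intermediate
9 | (5S)-3-methoxy-2-methyl-5-octyl-4a,5,6,7-tetrahydro-4H-chromene-4,8(8aH)-dione (Stetter adduct, ring-fusion centres C4a/C8a unassigned, not isolated) | CCCCCCCC[C@H]1CCC(=O)C2OC(C)=C(OC)C(=O)C12 | intermediate
10 | (S)-3-methoxy-2-methyl-5-octyl-6,7-dihydro-4H-chromene-4,8(5H)-dione | CCCCCCCC[C@H]1CCC(=O)c2oc(C)c(OC)c(=O)c12 | intermediate
11 | (5S,8R)-8-hydroxy-3-methoxy-2-methyl-5-octyl-5,6,7,8-tetrahydro-4H-chromen-4-one | CCCCCCCC[C@H]1CC[C@@H](O)c2oc(C)c(OC)c(=O)c12 | intermediate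
12 | sodium (5S,8R)-3-methoxy-2-methyl-5-octyl-4-oxo-5,6,7,8-tetrahydro-4H-chromen-8-olate (not isolated) | CCCCCCCC[C@H]1CC[C@@H]([O-])c2oc(C)c(OC)c(=O)c12.[Na+] | intermediate
13 | (5S,8R)-3,8-dimethoxy-2-methyl-5-octyl-5,6,7,8-tetrahydro-4H-chromen-4-one | CCCCCCCC[C@H]1CC[C@@H](OC)c2oc(C)c(OC)c(=O)c12 | intermediate
14 | (5S,8R)-1,3,8-trimethoxy-2-methyl-5-octyl-5,6,7,8-tetrahydroquinolin-4(1H)-one (Waltherione K) | CCCCCCCC[C@H]1CC[C@@H](OC)c2c1c(=O)c(OC)c(C)n2OC | target

**Step count**

Total steps: 8. Longest linear sequence: 7 (1 → 2 → 3 → 8 → 10 → 11 → 13 → 14).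

**Steps most likely to fail, with fallbacks**

Step 5 (key ring closure). The 6-endo Stetter mode onto a pyranone is without direct precedent. The adduct may also ring-open by β-elimination of the ring oxygen under base, which could erode C5. The fallback sets out from 8 and comes back at 9. Photoexcited (n-Bu4N)4[W10O32] (2 mol%, MeCN, 390 nm, 20 °C) abstracts the aldehyde hydrogen to give a nucleophilic acyl radical. This radical cyclises 6-endo onto C8a, and back hydrogen transfer to the α-keto radical gives 9 under neutral conditions. Compound 9 is then dehydrogenated with DDQ as in step 5 to reach 10. This fallback makes no compound outside the list (F0).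

Step 4 (relay Heck). The α-boryl pyranone may protodeboronate or transmetalate poorly under the oxidative conditions, and site selectivity or enantioselectivity may fall short for this heteroaryl partner. The fallback sets out from 3 and comes back at 8. Rhodium-catalysed asymmetric conjugate addition (Hayashi–Miyaura) of 3 to (E)-undec-2-enal is run with [RhCl(C2H4)2]2, (R,R)-2,5-diphenylbicyclo[2.2.2]octa-2,5-diene (enantiomer chosen for S), KOH, dioxane/H2O, 30 °C. It gives (S)-3-(5-methoxy-6-methyl-4-oxo-4H-pyran-3-yl)undecanal F1. Wittig methoxymethylenation with (methoxymethyl)triphenylphosphonium chloride and KN(SiMe3)2 in THF gives 3-methoxy-5-[(4S)-1-methoxydodec-1-en-4-yl]-2-methyl-4H-pyran-4-one F2. Mild acid hydrolysis (aqueous HCl, THF) of the enol ether gives 8.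

Step 8 (O→N–OMe exchange). The tetrasubstituted pyranone is hindered, O-methylhydroxylamine is a weak nucleophile, and oxime-ether formation at C4 or C8 epimerisation in the ring-opened stage are possible. The fallback sets out from 13 and comes back at 14. The more nucleophilic hydroxylamine (NH2OH·HCl, pyridine/EtOH, 70 °C) gives (5S,8R)-1-hydroxy-3,8-dimethoxy-2-methyl-5-octyl-5,6,7,8-tetrahydroquinolin-4(1H)-one F3. The acidic N–OH is then methylated on oxygen with MeI and K2CO3 in DMF at 20 °C to give 14.

**Further compounds**

F1 | step 4 | (S)-3-(5-methoxy-6-methyl-4-oxo-4H-pyran-3-yl)undecanal | CCCCCCCC[C@@H](CC=O)c1coc(C)c(OC)c1=O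
F2 | step 4 | 3-methoxy-5-[(4S)-1-methoxydodec-1-en-4-yl]-2-methyl-4H-pyran-4-one (E/Z mixture) | CCCCCCCC[C@@H](CC=COC)c1coc(C)c(OC)c1=O
F0 | step 5 | none | none
F3 | step 8 | (5S,8R)-1-hydroxy-3,8-dimethoxy-2-methyl-5-octyl-5,6,7,8-tetrahydroquinolin-4(1H)-one | CCCCCCCC[C@H]1CC[C@@H](OC)c2c1c(=O)c(OC)c(C)n2O
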